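# Synthesis proposal for (2S,3R,4S)-2-(4-hydroxy-3-methoxyphenyl)-3-hydroxymethyl-4-(4-hydroxy-3,5-dimethoxybenzoyl)tetrahydrofuran (24)

## Analysis of the target

Target 24 is a single tetrahydrofuran ring with three contiguous substituted carbons. Its atoms are labelled O1, C2 (bearing the 4-hydroxy-3-methoxyphenyl ring A), C3 (bearing the hydroxymethyl carbon C6), C4 (bearing the ketone carbon C7, which carries the 4-hydroxy-3,5-dimethoxyphenyl ring B) and C5 (the free CH2); the same labels are used for the corresponding atoms of every intermediate. The stereocentres are (2S,3R,4S): ring A and C6 are trans, C6 and the aroyl group are trans, so every vicinal pair is trans and ring A and the aroyl group are cis across the ring, which is the least strained arrangement. C2 and C3 are fixed once made, whereas C4 lies alpha to the aryl ketone and can be equilibrated. The sensitive groups are the two phenols, the electron-rich benzylic ether at C2 (ionised by acid, attacked by benzylic oxidants), and a ketone that is beta to the ring oxygen through C5 and can be reached by the C6 hydroxyl as a hemiketal when C6 and C7 are cis. The difficulty is to set three centres in the absolute sense from one source of chirality while placing C6 at the alcohol level and C7 at the ketone level on neighbouring carbons. The strategy rests on C3, which carries both the hydroxymethyl carbon C6 and the ring bond to C4: this is the pattern left when an oxirane spanning C3 and C6 is opened by one-electron reduction to a C3 radical that adds to a multiple bond at C4. Read this way, C5–O1 is an ether link to a propargylic carbon and the C7 ketone is the oxidised form of an exocyclic aryl-substituted alkene, that is, of an aryl alkyne acceptor.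

## Retrosynthetic reasoning

**Protecting groups (24 from 23).** Only O–Si bonds are cut. The two phenols and the C6 hydroxyl of 24 are traced to the tris-silyl ether 23, so that the last step is one fluoride-mediated desilylation and nothing on the skeleton has to change after the stereocentres are final.

**C4 configuration and C7 oxidation level (23 from 22, 21 and 18).** No skeletal bond is cut. The all-trans ketone 23 is taken back to its C4 epimer mixture 22, because C4 is the one centre that thermodynamics can set. Ketone 22 goes back to the benzylic alcohol 21, and 21 to the exocyclic aryl alkene 18 by hydroboration with oxidative work-up using 19. The forward sequence must put oxygen on C7 and hydrogen on C4; the C4 configuration obtained kinetically does not matter because it is corrected in 23. The silyl ether on C6 (18 from alcohol 16 and 17) keeps the C6 oxygen from closing onto C7 during equilibration.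

**Key disconnection (16 from 14).** The C3–C4 bond is cut. It is the only ring C–C bond whose two ends can be derived from an oxirane carbon (C3, with C6 as the other oxirane carbon) and an alkyne carbon (C4, with C7 as the aryl-bearing alkyne carbon). Cutting it reduces the ring to the acyclic epoxy propargyl ether 14. The forward reaction has to open the oxirane at C3 by single-electron transfer from a trivalent titanium reductant, close the ring 5-exo onto the alkyne, and place C6 trans to ring A. It makes the ring, one skeletal bond and the C3 stereocentre, and leaves the C6 hydroxyl free.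

**Ether bond (14 from 7 and 13).** The O1–C5 bond is cut. This separates the molecule into a ring A half, the erythro epoxy alcohol 7 that holds the only stereocentre that must be controlled (C2), and a ring B half, the propargylic bromide 13. The forward O-alkylation must avoid a free alkoxide next to the oxirane, which could trigger a Payne rearrangement.

**Ring B fragment (13 from 11, 9, 10, 8).** The aryl–alkyne bond is cut. Bromide 13 comes from alcohol 11 with 12, and 11 from a Sonogashira coupling of the silylated aryl bromide 9 with propargyl alcohol 10; 9 is the silyl ether of the bromophenol 8 made with 2. The aryl–alkyne bond is made on a simple compound, where forcing conditions do no harm.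

**Ring A fragment (7 from 5, 3, 4, 1).** The C2–C3 bond is cut. Epoxy alcohol 7 is the fast-formed product of a Sharpless kinetic resolution of the racemic allylic alcohol 5 with 6, and 5 is the adduct of the vinyl nucleophile 4 and the silylated vanillin 3 (from 1 and 2). The resolution sets C2 in the absolute sense; the oxirane carbon configuration is set as well but is lost later in the radical.

## Alternatives that were turned down

**Alternative 1:** The ring is cut at O1–C2 and C2–C3, and the C4–C5 bond is traced to a 1,2-shift. C2 then comes from aldehyde 3 and the rest from a five-carbon tertiary allylic diol A2 that carries ring B and a hydroxyl on C7 and the second hydroxyl on C5; the key step would give the all-trans keto acetate A1.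
- Forward step: 3 and A2 are condensed to a cyclic acetal, a strong Lewis acid opens it to an oxocarbenium ion at C2, the alkene attacks C2, and C5 migrates from C7 to the cationic C4 while C7 becomes the ketone.
- For it: one operation makes the ring, three bonds, all three stereocentres and the ketone at its final oxidation level. No C4 equilibration and no alkene-to-ketone conversion follow. On these points it is stronger than the chosen route.
- Against it: C7 of A2 is a tertiary carbinol that is allylic and attached to the very electron-rich ring B. Under the Lewis acid, ionisation at C7 competes with acetal opening and would destroy the only stereocentre from which the absolute configuration is relayed. The relay runs through a chair whose sense depends on ring B sitting equatorial ((R)-A2 would be needed in that case), and a competing oxonia-Cope/aldol pathway can erode it. The oxocarbenium ion from 3 is stabilised by the para oxygen and is a weak electrophile. A2 as a single enantiomer needs an asymmetric construction of a tertiary alcohol that costs about as many steps as the whole front end of the chosen route.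
- Comparison: the chosen strategy sets only C3 in its key step, but does so under neutral reducing conditions in which neither aryl-bearing carbon can ionise, and it takes its absolute configuration from a secondary carbinol made by a standard resolution.

**Alternative 2:** O1–C2 and C3–C4 are cut. This gives a racemic 2-(1-arylvinyl)oxirane A4 (ring B, C4, C5, C7) and a benzylidene malonate A5 (ring A, C2, C3); the annulation product would be the 2,4-cis tetrahydrofuran 3,3-diester A3.
- Forward step: zerovalent palladium ionises A4 to a π-allyl complex bearing an alkoxide, the alkoxide adds to the β-carbon of A5, and the malonate carbanion closes on the allyl terminus C4.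
- For it: it is convergent and catalytic, forms two bonds and the ring at once, takes chirality from a ligand instead of a resolution, and fixes the 2,4-cis relation directly. In convergence and in the economy of the asymmetric step it is stronger than the chosen route.
- Against it: A5 carries a para-oxygen donor and is a poor, reversible acceptor for the alkoxide, so turnover and enantiocontrol are both at risk. C3 arrives as a quaternary diester that must lose one ester and have the other reduced, so its configuration is set only later by protonation. The 1-arylvinyl group must be cleaved oxidatively to the C7 ketone in the presence of two electron-rich arenes.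
- Comparison: the steps after the key step are not fewer than in the chosen route, which delivers C3 with its hydroxymethyl group at the right oxidation level and trans to ring A directly from the oxirane.

**Alternative 3:** Only C2–C3 is cut. The precursor is an α-diazo γ-lactone A7 in which C3 is the diazo carbon, C6 the lactone carbonyl, C7 the lactone carbinol carbon bearing ring B, and C4 carries a CH2–O–CH2 link to ring A; the key step would give the cis-fused bicyclic lactone A6.
- Forward step: a dirhodium tetracarboxylate catalyst turns A7 into a carbenoid at C3 that inserts into the benzylic C–H bond next to the ether oxygen (C2), closing the tetrahydrofuran with ring A on the convex face.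
- For it: a C–H bond serves as the functional group at C2, the rigid bicycle makes the 2,3 relation predictable, and both arenes and both side-chain carbons are already in place. In bond economy at C2 it is the most direct of the four.
- Against it: the lactone ties C6 and C7 to one face, so A6 has the C4 configuration opposite to the target and needs the same epimerisation as the chosen route. C6 is at the acid level and C7 at the alcohol level, the reverse of what is needed, so unfolding requires reduction, differentiation of a primary from a benzylic secondary alcohol, and oxidation. The carbenoid has other outlets (oxonium ylide formation at O1, addition to the electron-rich ring A). A7, with two stereocentres and a diazo group, needs a longer enantioselective sequence than 14.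
- Comparison: after the key step the burden is similar, but before it the route is longer and less convergent, whereas the radical closure uses a precursor assembled from two simple halves in one ether-forming step.

Key step: step 8

## Route

Remark on the chemistry: both phenols are carried as triisopropylsilyl ethers, which should withstand the alkaline peroxide of step 10 and the amidine base of step 12 better than smaller silyl groups.

Assumption: 4-bromo-2,6-dimethoxyphenol (8) and diisopropyl D-(−)-tartrate are taken as commercial. Reagents that only mediate a step are named on the Conditions line and carry no number.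

Step 1
Reactants: 1 vanillin; 2 chlorotriisopropylsilane
Product: 3 3-methoxy-4-(triisopropylsilyloxy)benzaldehyde
Conditions: imidazole, DMF, rt
Reagents that add atoms: chlorotriisopropylsilane (2), CC(C)[Si](Cl)(C(C)C)C(C)C
Why: Imidazole-promoted silylation of the phenol removes the acidic proton before the Grignard step and should proceed cleanly on this unhindered phenol.

Step 2
Reactants: 3 3-methoxy-4-(triisopropylsilyloxy)benzaldehyde; 4 vinylmagnesium bromide
Product: 5 racemic 1-[3-methoxy-4-(triisopropylsilyloxy)phenyl]prop-2-en-1-ol
Conditions: THF, −78 °C to 0 °C; aqueous quench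
Reagents that add atoms: vinylmagnesium bromide (4), C=C[Mg]Br
Why: Grignard addition to the aryl aldehyde forms the C2–C3 bond; the product is deliberately racemic because the next step resolves it.

Step 3
Reactants: 5 racemic 1-[3-methoxy-4-(triisopropylsilyloxy)phenyl]prop-2-en-1-ol; 6 tert-butyl hydroperoxide
Product: 7 (R)-[3-methoxy-4-(triisopropylsilyloxy)phenyl][(S)-oxiran-2-yl]methanol (erythro)
Conditions: Ti(OiPr)4 (cat.), diisopropyl D-(−)-tartrate, 6 (0.45 equiv), 4 Å MS, CH2Cl2, −20 °C; stopped below half conversion
Reagents that add atoms: tert-butyl hydroperoxide (6), CC(C)(C)OO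
Why: Sharpless kinetic resolution: with the D-(−)-tartrate the (S)-alcohol should be epoxidised much faster than the (R)-alcohol, with oxygen delivered to the alkene face that gives the erythro epoxy alcohol. The product therefore has the (S)-oxirane carbon and the carbinol carbon that becomes C2 of the target (its descriptor changes from S to R only because oxiranyl outranks aryl).

Step 4
Reactants: 8 4-bromo-2,6-dimethoxyphenol; 2 chlorotriisopropylsilane
Product: 9 (4-bromo-2,6-dimethoxyphenoxy)triisopropylsilane
Conditions: imidazole, DMF, 40 °C
Reagents that add atoms: chlorotriisopropylsilane (2), CC(C)[Si](Cl)(C(C)C)C(C)C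
Why: Silylation of the phenol flanked by two methoxy groups is slower than in step 1 but should go to completion with gentle warming; the crowded silyl ether is correspondingly robust.

Step 5
Reactants: 9 (4-bromo-2,6-dimethoxyphenoxy)triisopropylsilane; 10 propargyl alcohol
Product: 11 3-[3,5-dimethoxy-4-(triisopropylsilyloxy)phenyl]prop-2-yn-1-ol
Conditions: Pd(PhCN)2Cl2 (cat.), P(tBu)3 (cat.), CuI (cat.), iPr2NH, dioxane, rt
Reagents that add atoms: propargyl alcohol (10), C#CCO
Why: Sonogashira coupling; the bulky electron-rich phosphine should allow zerovalent palladium to insert into the electron-rich aryl bromide at room temperature, and the free propargylic hydroxyl is tolerated.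

Step 6
Reactants: 11 3-[3,5-dimethoxy-4-(triisopropylsilyloxy)phenyl]prop-2-yn-1-ol; 12 carbon tetrabromide
Product: 13 [4-(3-bromoprop-1-yn-1-yl)-2,6-dimethoxyphenoxy]triisopropylsilane
Conditions: PPh3, CH2Cl2, 0 °C
Reagents that add atoms: carbon tetrabromide (12), BrC(Br)(Br)Br
Why: Appel reaction: the alcohol is activated as an alkoxyphosphonium ion and displaced by bromide under neutral conditions that leave the aryl silyl ether untouched.

Step 7
Reactants: 7 (R)-[3-methoxy-4-(triisopropylsilyloxy)phenyl][(S)-oxiran-2-yl]methanol; 13 [4-(3-bromoprop-1-yn-1-yl)-2,6-dimethoxyphenoxy]triisopropylsilane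
Product: 14 (S)-2-[(R)-[3-methoxy-4-(triisopropylsilyloxy)phenyl]{3-[3,5-dimethoxy-4-(triisopropylsilyloxy)phenyl]prop-2-yn-1-yloxy}methyl]oxirane (erythro epoxy propargyl ether)
Conditions: Ag2O, 4 Å MS, CH2Cl2, rt, dark
Reagents that add atoms: none
Why: Ag2O-promoted O-alkylation: halide abstraction activates the propargylic bromide toward the neutral alcohol, so no free alkoxide sits next to the oxirane and a Payne rearrangement is avoided; no bond to a stereocentre is broken.

Step 8
Reactants: 14 erythro epoxy propargyl ether
Product: 16 [(2S,3R)-4-[3,5-dimethoxy-4-(triisopropylsilyloxy)benzylidene]-2-[3-methoxy-4-(triisopropylsilyloxy)phenyl]tetrahydrofuran-3-yl]methanol (alkene geometry not fixed), via bis(chlorotitanocene) adduct 15 (not isolated)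
Conditions: Cp2TiCl2, Zn dust, THF, rt (gives Cp2TiCl), added slowly to 14 in THF, rt; then 1 M HCl
Reagents that add atoms: none
Why: Cp2TiCl, a trivalent titanium one-electron donor made from Cp2TiCl2 and Zn, binds the oxirane oxygen and cleaves the C3–O bond homolytically, giving the secondary C3 radical (preferred over a primary radical at C6) and a tetravalent titanium alkoxide on C6. The C3 radical adds to the proximal alkyne carbon C4 in a 5-exo-dig closure that forms C3–C4 and the tetrahydrofuran ring; the aryl-stabilised vinyl radical at C7 is captured by a second Cp2TiCl (or takes hydrogen from THF), and the acid work-up protonates the titanium–carbon and titanium–oxygen bonds. The closest known reaction type is the titanocene-mediated reductive opening of epoxides followed by 5-exo radical cyclisation onto alkynes and alkenes, which has been applied to epoxy propargyl and epoxy allyl ethers of this kind. The new stereocentre C3 is controlled by C2: in the chair-like transition state ring A sits pseudo-equatorial and the titanoxymethyl group on the radical carbon turns away from it, which should give the 2,3-trans product. The oxirane carbon becomes planar in the radical, so only the carbinol configuration of 14 is carried into the product. The step needs ring closure to outrun reduction of the C3 radical by a second titanium, which would end in β-elimination of an oxygen substituent; the aryl-activated alkyne, the oxygen in the tether and the slow addition of the reductant should secure this. Silyl ethers, the benzylic ether and both arenes are inert to the reagent.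

Step 9
Reactants: 16 [(2S,3R)-4-arylmethylene-2-aryltetrahydrofuran-3-yl]methanol; 17 tert-butylchlorodimethylsilane
Product: 18 tert-butyl{[(2S,3R)-4-[3,5-dimethoxy-4-(triisopropylsilyloxy)benzylidene]-2-[3-methoxy-4-(triisopropylsilyloxy)phenyl]tetrahydrofuran-3-yl]methoxy}dimethylsilane
Conditions: imidazole, CH2Cl2, 0 °C to rt
Reagents that add atoms: tert-butylchlorodimethylsilane (17), CC(C)(C)[Si](C)(C)Cl
Why: Silylation of the primary alcohol distinguishes the C6 oxygen from the C7 oxygen that is introduced next, and prevents a cis C6 hydroxyl from trapping the later ketone as a bicyclic hemiketal during equilibration.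

Step 10
Reactants: 18 silyl ether of the exocyclic aryl alkene; 19 hydrogen peroxide
Product: 21 [3,5-dimethoxy-4-(triisopropylsilyloxy)phenyl]{4-[(tert-butyldimethylsilyloxy)methyl]-5-[3-methoxy-4-(triisopropylsilyloxy)phenyl]tetrahydrofuran-3-yl}methanol with (2S,3R,4R) ring configuration expected (3,4-cis) as a mixture of C7 epimers, via C7 alkylborane 20 (not isolated)
Conditions: BH3·SMe2, THF, 0 °C to rt; then aq. NaOH, 30% H2O2, 0 °C
Reagents that add atoms: hydrogen peroxide (19), OO
Why: Hydroboration–oxidation of the trisubstituted alkene should place boron on the less substituted benzylic carbon C7 and hydrogen on C4 in a syn addition from the face opposite the C3 substituent, so the 3,4-cis isomer is expected. Oxidation replaces boron by hydroxyl with retention; neither the C4 nor the C7 configuration matters, since C7 is oxidised in step 11 and C4 is equilibrated in step 12.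

Step 11
Reactants: 21 C7 benzylic alcohol (C7 epimers)
Product: 22 [3,5-dimethoxy-4-(triisopropylsilyloxy)phenyl]{4-[(tert-butyldimethylsilyloxy)methyl]-5-[3-methoxy-4-(triisopropylsilyloxy)phenyl]tetrahydrofuran-3-yl}methanone, mainly the (2S,3R,4R) 3,4-cis isomer
Conditions: DMP, CH2Cl2, 0 °C to rt
Reagents that add atoms: none
Why: Dess–Martin oxidation converts both C7 epimers into one aryl ketone under mild conditions compatible with the silyl ethers and the benzylic ether.

Step 12
Reactants: 22 aryl ketone, mainly 3,4-cis
Product: 23 [3,5-dimethoxy-4-(triisopropylsilyloxy)phenyl]{(2S,3R,4S)-configured 4-[(tert-butyldimethylsilyloxy)methyl]-5-[3-methoxy-4-(triisopropylsilyloxy)phenyl]tetrahydrofuran-3-yl}methanone (all-trans)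
Conditions: DBU (cat.), toluene, rt to 40 °C
Reagents that add atoms: none
Why: Base-mediated epimerisation through the enolate alpha to the aryl ketone: C3 cannot epimerise and anchors C4, and the all-trans arrangement is the least strained, so the equilibrium should lie on the side of 23. β-Elimination of the ring oxygen should be slow because the C5–O1 bond lies close to the nodal plane of the exocyclic enolate, and the silyl ether on C6 keeps the cis isomer from being stabilised as a hemiketal.

Step 13
Reactants: 23 all-trans tris-silyl ketone
Product: 24 (4-hydroxy-3,5-dimethoxyphenyl)[(2S,3R,4S)-configured 5-(4-hydroxy-3-methoxyphenyl)-4-(hydroxymethyl)tetrahydrofuran-3-yl]methanone (target; ring labels O1, C2 ring A, C3 hydroxymethyl, C4 aroyl)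
Conditions: TBAF, AcOH, THF, 0 °C to rt
Reagents that add atoms: none
Why: Fluoride-mediated desilylation should cleave both aryl silyl ethers and the primary silyl ether in one operation; the acetic acid buffer keeps phenoxide and enolate concentrations low so that C4 is not disturbed.

## Compound list

1 | vanillin | COc1cc(C=O)ccc1O | starting material
2 | chlorotriisopropylsilane | CC(C)[Si](Cl)(C(C)C)C(C)C | starting material
3 | 3-methoxy-4-(triisopropylsilyloxy)benzaldehyde | COc1cc(C=O)ccc1O[Si](C(C)C)(C(C)C)C(C)C | intermediate
4 | vinylmagnesium bromide | C=C[Mg]Br | starting material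
5 | racemic 1-[3-methoxy-4-(triisopropylsilyloxy)phenyl]prop-2-en-1-ol | COc1cc(C(O)C=C)ccc1O[Si](C(C)C)(C(C)C)C(C)C | intermediate
6 | tert-butyl hydroperoxide | CC(C)(C)OO | starting material
7 | (R)-[3-methoxy-4-(triisopropylsilyloxy)phenyl][(S)-oxiran-2-yl]methanol (erythro) | COc1cc([C@@H](O)[C@@H]2CO2)ccc1O[Si](C(C)C)(C(C)C)C(C)C | intermediate
8 | 4-bromo-2,6-dimethoxyphenol | COc1cc(Br)cc(OC)c1O | starting material
9 | (4-bromo-2,6-dimethoxyphenoxy)triisopropylsilane | COc1cc(Br)cc(OC)c1O[Si](C(C)C)(C(C)C)C(C)C | intermediate
10 | propargyl alcohol | C#CCO | starting material
11 | 3-[3,5-dimethoxy-4-(triisopropylsilyloxy)phenyl]prop-2-yn-1-ol | COc1cc(C#CCO)cc(OC)c1O[Si](C(C)C)(C(C)C)C(C)C | intermediate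
12 | carbon tetrabromide | BrC(Br)(Br)Br | starting material
13 | [4-(3-bromoprop-1-yn-1-yl)-2,6-dimethoxyphenoxy]triisopropylsilane | COc1cc(C#CCBr)cc(OC)c1O[Si](C(C)C)(C(C)C)C(C)C | intermediate
14 | erythro epoxy propargyl ether: (R)-carbinol carbon bearing ring A, an (S)-oxiranyl group and the 3-(ring B)prop-2-ynyl ether | COc1cc([C@@H](OCC#Cc2cc(OC)c(O[Si](C(C)C)(C(C)C)C(C)C)c(OC)c2)[C@@H]2CO2)ccc1O[Si](C(C)C)(C(C)C)C(C)C | intermediate
15 | bis(chlorotitanocene) adduct: cyclised product with Cp2TiCl on the C6 oxygen and on C7 (cyclopentadienyl rings drawn sigma-bonded) | COc1cc([C@H]2OCC(=C(c3cc(OC)c(O[Si](C(C)C)(C(C)C)C(C)C)c(OC)c3)[Ti](Cl)(C3C=CC=C3)C3C=CC=C3)[C@@H]2CO[Ti](Cl)(C2C=CC=C2)C2C=CC=C2)ccc1O[Si](C(C)C)(C(C)C)C(C)C | intermediate (not isolated)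
16 | (2S,3R)-2-aryl(ring A)-3-hydroxymethyl-4-[aryl(ring B)methylene]tetrahydrofuran, 2,3-trans, alkene geometry not fixed | COc1cc([C@H]2OCC(=Cc3cc(OC)c(O[Si](C(C)C)(C(C)C)C(C)C)c(OC)c3)[C@@H]2CO)ccc1O[Si](C(C)C)(C(C)C)C(C)C | intermediate
17 | tert-butylchlorodimethylsilane | CC(C)(C)[Si](C)(C)Cl | starting material
18 | tert-butyldimethylsilyl ether of 16 at the C6 oxygen | COc1cc([C@H]2OCC(=Cc3cc(OC)c(O[Si](C(C)C)(C(C)C)C(C)C)c(OC)c3)[C@@H]2CO[Si](C)(C)C(C)(C)C)ccc1O[Si](C(C)C)(C(C)C)C(C)C | intermediate
19 | hydrogen peroxide | OO | starting material
20 | C7 alkylborane from 18 (boron on C7, hydrogen on C4, 3,4-cis expected, C7 epimers) | COc1cc([C@H]2OC[C@H](C(B)c3cc(OC)c(O[Si](C(C)C)(C(C)C)C(C)C)c(OC)c3)[C@@H]2CO[Si](C)(C)C(C)(C)C)ccc1O[Si](C(C)C)(C(C)C)C(C)C | intermediate (not isolated)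
21 | C7 benzylic alcohol, ring (2S,3R,4R) expected (2,3-trans, 3,4-cis), C7 epimers | COc1cc([C@H]2OC[C@H](C(O)c3cc(OC)c(O[Si](C(C)C)(C(C)C)C(C)C)c(OC)c3)[C@@H]2CO[Si](C)(C)C(C)(C)C)ccc1O[Si](C(C)C)(C(C)C)C(C)C | intermediate
22 | C7 aryl ketone, mainly (2S,3R,4R) (3,4-cis) | COc1cc([C@H]2OC[C@H](C(=O)c3cc(OC)c(O[Si](C(C)C)(C(C)C)C(C)C)c(OC)c3)[C@@H]2CO[Si](C)(C)C(C)(C)C)ccc1O[Si](C(C)C)(C(C)C)C(C)C | intermediate
23 | all-trans (2S,3R,4S) tris-silyl ketone | COc1cc([C@H]2OC[C@@H](C(=O)c3cc(OC)c(O[Si](C(C)C)(C(C)C)C(C)C)c(OC)c3)[C@@H]2CO[Si](C)(C)C(C)(C)C)ccc1O[Si](C(C)C)(C(C)C)C(C)C | intermediate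
24 | (2S,3R,4S)-2-(4-hydroxy-3-methoxyphenyl)-3-hydroxymethyl-4-(4-hydroxy-3,5-dimethoxybenzoyl)tetrahydrofuran | COc1cc([C@H]2OC[C@@H](C(=O)c3cc(OC)c(O)c(OC)c3)[C@@H]2CO)ccc1O | target

## Step count and least certain steps

Total step count: 13. Longest linear sequence: 10 steps (steps 1, 2, 3 and 7 to 13 from vanillin 1; the ring B branch, steps 4, 5, 6 and 7 to 13 from 8, is equally long).

**Step 8 (key step).** The most likely failure is reduction of the C3 radical by a second trivalent titanium before ring closure, followed by β-elimination that removes the oxirane oxygen or expels the propargylic ether. This is a competition between a bimolecular capture and a unimolecular closure, so it grows if the reductant concentration is high. Incomplete trans control at C3 is the second risk.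
Fallback: set out from 14 and make the same C3–C4 bond by a tin hydride chain instead of a metal-centred radical. Hydrolytic opening of the oxirane at its terminal carbon with a matched (salen)Co(OAc) catalyst and water in THF should give the diol F1. Silylation with tert-butylchlorodimethylsilane and imidazole at 0 °C should select the primary hydroxyl and give the mono-silyl ether F2. Phenyl chlorothionoformate with pyridine and DMAP would convert the remaining C3 hydroxyl into the O-phenyl thionocarbonate F3. Slow addition of Bu3SnH and AIBN to F3 in toluene at 80 °C (Barton–McCombie radical generation) should produce the same C3 radical, which closes 5-exo-dig onto the alkyne; the vinyl radical takes hydrogen from the stannane. The product is 18, so the route is rejoined after step 9.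

**Step 3.** The epoxy alcohol is harvested as the product of a kinetic resolution, so its enantiomeric purity is limited by the selectivity factor and falls as conversion approaches one half. The titanium Lewis acid may also open the oxirane of an electron-rich benzylic epoxy alcohol.
Fallback: set out from 5 and resolve by enzymatic acylation instead. Candida antarctica lipase B with vinyl acetate in tert-butyl methyl ether should acetylate the (R)-alcohol to the acetate F5 and leave the (S)-allylic alcohol F4, following the usual size-based selectivity of this lipase for secondary alcohols. After separation, F4 would be epoxidised with Ti(OiPr)4, diisopropyl D-(−)-tartrate and 6; substrate and reagent are then matched and no resolution is asked of the epoxidation. This returns to 7.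

**Step 7.** The hindered secondary benzylic alcohol may alkylate slowly, and silver-assisted ionisation of the aryl-substituted propargylic bromide may consume the electrophile faster than the ether forms.
Fallback: set out from 7 and attach ring B after the ether is in place. Alkylation with the small, unhindered propargyl bromide (Ag2O, or NaH with Bu4NI in THF at 0 °C) should give the terminal propargyl ether F6. Sonogashira coupling of F6 with 9 under the conditions of step 5 (room temperature, hindered amine, so the oxirane is not opened) returns to 14.

**Step 10.** The electron-donating ring B may divert some boron to C4, the benzylic borane may be lost by protonolysis, and the alkaline peroxide may begin to cleave an aryl silyl ether.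
Fallback: set out from 18 and install the C7 oxygen by a route whose regiochemistry does not depend on the borane. Upjohn dihydroxylation (OsO4 cat., N-methylmorpholine N-oxide) should give the C4,C7-diol F7. Dess–Martin oxidation of its secondary benzylic hydroxyl would give the α-hydroxy ketone F8. SmI2 in THF/MeOH at −78 °C should remove the tertiary α-hydroxyl by reductive cleavage and protonation of the samarium enolate, giving the ketone as a C4 epimer mixture. This returns to 22, before the equilibration.

**Step 12.** Enolisation of the hindered aryl ketone may be slow, the amidine may start to remove an aryl silyl group (the resulting para-phenoxide would shut down enolisation), and some ring opening by β-elimination of O1 cannot be excluded.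
Fallback: set out from 22 and give up enolate chemistry. Equilibration through the enol with a catalytic anhydrous sulfonic acid (p-toluenesulfonic acid, toluene, 40 to 60 °C) has no anionic driving force for β-elimination. Because C3 cannot epimerise, any reversible ionisation at benzylic C2 under these conditions should also relax toward the all-trans arrangement. This returns to 23.

## Further compounds

F1 | step 8 | diol from opening of the oxirane of 14 at C6 (C3 secondary hydroxyl, C6 primary hydroxyl; configurations as in 14) | COc1cc([C@@H](OCC#Cc2cc(OC)c(O[Si](C(C)C)(C(C)C)C(C)C)c(OC)c2)[C@@H](O)CO)ccc1O[Si](C(C)C)(C(C)C)C(C)C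
F2 | step 8 | C6 tert-butyldimethylsilyl ether of F1 | COc1cc([C@@H](OCC#Cc2cc(OC)c(O[Si](C(C)C)(C(C)C)C(C)C)c(OC)c2)[C@@H](O)CO[Si](C)(C)C(C)(C)C)ccc1O[Si](C(C)C)(C(C)C)C(C)C
F3 | step 8 | O-phenyl thionocarbonate of F2 at the C3 oxygen | COc1cc([C@@H](OCC#Cc2cc(OC)c(O[Si](C(C)C)(C(C)C)C(C)C)c(OC)c2)[C@@H](OC(=S)Oc2ccccc2)CO[Si](C)(C)C(C)(C)C)ccc1O[Si](C(C)C)(C(C)C)C(C)C
F4 | step 3 | (S)-1-[3-methoxy-4-(triisopropylsilyloxy)phenyl]prop-2-en-1-ol | COc1cc([C@@H](O)C=C)ccc1O[Si](C(C)C)(C(C)C)C(C)C
F5 | step 3 | (R)-1-[3-methoxy-4-(triisopropylsilyloxy)phenyl]prop-2-en-1-yl acetate | COc1cc([C@H](OC(C)=O)C=C)ccc1O[Si](C(C)C)(C(C)C)C(C)C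
F6 | step 7 | terminal propargyl ether of 7 (configurations as in 7) | COc1cc([C@@H](OCC#C)[C@@H]2CO2)ccc1O[Si](C(C)C)(C(C)C)C(C)C
F7 | step 10 | C4,C7-diol from dihydroxylation of 18 (C4 and C7 configurations not fixed) | COc1cc([C@H]2OCC(O)(C(O)c3cc(OC)c(O[Si](C(C)C)(C(C)C)C(C)C)c(OC)c3)[C@@H]2CO[Si](C)(C)C(C)(C)C)ccc1O[Si](C(C)C)(C(C)C)C(C)C
F8 | step 10 | C4-hydroxy C7-ketone from oxidation of F7 (C4 configuration not fixed) | COc1cc([C@H]2OCC(O)(C(=O)c3cc(OC)c(O[Si](C(C)C)(C(C)C)C(C)C)c(OC)c3)[C@@H]2CO[Si](C)(C)C(C)(C)C)ccc1O[Si](C(C)C)(C(C)C)C(C)C
F0 | step 12 | none | none
A1 | alternative 1 | all-trans 2-aryl-3-acetoxymethyl-4-aroyltetrahydrofuran, both phenols as triisopropylsilyl ethers | COc1cc([C@H]2OC[C@@H](C(=O)c3cc(OC)c(O[Si](C(C)C)(C(C)C)C(C)C)c(OC)c3)[C@@H]2COC(C)=O)ccc1O[Si](C(C)C)(C(C)C)C(C)C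
A2 | alternative 1 | (R,E)-5-acetoxy-2-[3,5-dimethoxy-4-(triisopropylsilyloxy)phenyl]pent-3-ene-1,2-diol | OC[C@](O)(c1cc(OC)c(O[Si](C(C)C)(C(C)C)C(C)C)c(OC)c1)/C=C/COC(C)=O
A3 | alternative 2 | dimethyl 2,4-cis-2-aryl-4-(1-arylvinyl)tetrahydrofuran-3,3-dicarboxylate | COc1cc([C@H]2OC[C@@H](C(=C)c3cc(OC)c(O[Si](C)(C)C(C)(C)C)c(OC)c3)C2(C(=O)OC)C(=O)OC)ccc1O[Si](C)(C)C(C)(C)C
A4 | alternative 2 | racemic 2-{1-[4-(tert-butyldimethylsilyloxy)-3,5-dimethoxyphenyl]vinyl}oxirane | C=C(c1cc(OC)c(O[Si](C)(C)C(C)(C)C)c(OC)c1)C1CO1
A5 | alternative 2 | dimethyl 2-[4-(tert-butyldimethylsilyloxy)-3-methoxybenzylidene]malonate | COC(=O)C(=Cc1ccc(O[Si](C)(C)C(C)(C)C)c(OC)c1)C(=O)OC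
A6 | alternative 3 | cis-fused 2,6-diaryl-3,7-dioxabicyclo[3.3.0]octan-8-one with ring A exo | COc1cc([C@H]2OC[C@H]3[C@@H]2C(=O)O[C@@H]3c2cc(OC)c(O[Si](C)(C)C(C)(C)C)c(OC)c2)ccc1O[Si](C)(C)C(C)(C)C
A7 | alternative 3 | 3-diazo-5-aryl(ring B)-4-[(ring A benzyloxy)methyl]dihydrofuran-2-one | COc1cc(COC[C@H]2C(=[N+]=[N-])C(=O)O[C@@H]2c2cc(OC)c(O[Si](C)(C)C(C)(C)C)c(OC)c2)ccc1O[Si](C)(C)C(C)(C)C
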